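The earlier runs and the new flask are simulated on assumed constants; noise was put on by code.

1. Left to late times the larch run loses target: it reads 28.8% at 15.0 min but 26.7% at 25.0 min. So my decision for the next flask is when to stop it, and that hangs on whether the larch curve still holds at the new charge.

- larch: solid substrate 0.10 M; coupling partner 1.8 equiv; run made earlier
- flask: solid substrate 0.050 M; coupling partner 1.80 equiv; time 2.0 h

- larch (time / min: target / %, solid substrate / %): 2.00: 9.4, 81.4; 3.00: 12.1, 76.9; 5.00: 17.6, 67.1; 8.00: 23.9, 51.9; 15.0: 28.8, 24.4; 25.0: 26.7, 0.6

(readings scatter by 0.5 percentage points)

- as a solid, counted per litre of solution: solid substrate
- on the list of suspects stand: dissolved substrate + coupling partner -> target; target <-> isomer of the product; solid substrate <-> dissolved substrate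
- at the start none of the solid substrate is in solution

* when, up to 2.0 h, the flask holds most target
* the amount of target, in percent of the solid substrate charged, at that time

2. I run a straight line through the solid substrate readings at 5.00 min and 8.00 min back to the start, and it lands short of the full charge. I read that shortfall as the standing pool, the [dissolved substrate] held while solid substrate remains, 7.57 mM.

3. If [dissolved substrate] stays at that pool and the equivalents are kept, [coupling partner] goes with the charge, so the rate of making target, counted in percent of the charge, doesn't change with the charge, and a first-order loss to isomer of the product doesn't either. I therefore expect the flask to follow the larch curve in percent until its solid substrate is gone, which comes when the larch solid substrate reads 7.57%.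

4. The larch run passes that reading near 0.368 h, later than the top of a parabola through the last three target readings, 0.301 h. So I charge 0.050 M, keep 1.80 equiv, stop at that top rather than at 2.0 h, and expect a little above 28.8%.

5. The forecast says 28% at 0.26 h, earlier than my time, holding that “solubility stays fixed in molar terms”.

6. The flask holds most target, 29.5%, at 0.326 h, later than the forecast. Solid substrate in the flask already stands at 0% at that time, so my 0.368 h ran late. The pool gives 15.1% of this flask's charge as dissolved substrate, and the flask holds 16.3% of dissolved substrate at 0.200 h, while solid substrate stands at 26.1%.

    dissolved substrate + coupling partner → target (k = 4.00 M⁻¹ min⁻¹)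
    target ⇌ isomer of the product (K = 5.10, k = 0.160 min⁻¹)
    solid substrate ⇌ dissolved substrate, rate k3*(cs3 - [dissolved substrate]) while solid is left; crystals form when [dissolved substrate] > cs3 (solubility = 8.30 mM, k = 12.0 min⁻¹)

7. In a neighbouring flask charged with 0.013 M of solid substrate, equivalents and time held, the pool is 58.2% of the charge, so that neighbour should leave the larch curve at a larch solid substrate reading of 50.6%, close to the larch reading of 51.9% at 8.00 min, where larch target reads 23.9%. The computed best of that neighbour flask is 25.1%.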